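**Retrosynthetic overview**

1. The oxirane is closed last: the tertiary oxygen on the methyl-bearing carbon of ring A displaces a mesylate on the neighbouring CH. Before that, ketone 23 comes from one flask in which enone 7 takes up an isopropenyl group and its enolate is alkylated by the ring B allylic iodide 21.
2. Enone 7 comes from (S)-6-hydroxy-6-methylcyclohex-2-en-1-one 6, made from methyl vinyl ketone 3 and 3-nitropropanal 2 by a nitro-Michael / crossed-benzoin / nitrous-acid-loss domino. This one operation makes the ring A CH2–CH(isopropenyl) bond and the C(CH3)(O)–CH(O) bond that becomes the C–C bond of the epoxide.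
3. Enabling feature: the trisubstituted oxirane of ring A (the 7-oxabicyclo[4.1.0]heptane). Its two carbons are vicinal C–O carbons, a methyl-bearing quaternary carbon next to a CH, i.e. a masked tertiary α-ketol. Together with the two ring CH2 groups and the methyl they are the four carbons of methyl vinyl ketone; the other three ring carbons come from the nitro aldehyde.
4. Iodide 21 comes from (S)-cyclohex-3-ene-1-carboxylic acid 8: bromolactonisation, epoxide, diaxial bromide opening, oxidation, methyl addition anti to bromine (syn-bromohydrin), then equilibration of the acyl-bearing ring carbon.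
5. Ring order: ring B is bought as the cyclohexene acid; ring A is built in step 2; the oxirane ring is formed in step 17.

Key step: step 2

Assumption: the antipode of the aminoindanol-derived triazolium precatalyst is chosen that delivers the (S)-ketol; its sense of induction is taken from the catalyst family, not claimed as an observation.

**Route**

Step 1
Reactants: 1 acrolein
Product: 2 3-nitropropanal
Conditions: NaNO2, AcOH, THF/H2O, 0 °C; used crude
Reagents that add atoms: sodium nitrite, [Na+].[O-]N=O
Why: Buffered conjugate addition of nitrite through nitrogen to the enal (nitro-Michael type hydronitration) gives the β-nitro aldehyde; no stereocentre is formed.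

Step 2
Reactants: 2 3-nitropropanal; 3 methyl vinyl ketone
Product: 6 (S)-6-hydroxy-6-methylcyclohex-2-en-1-one, via Michael adduct 4 (not isolated), via nitro ketol 5 (not isolated)
Conditions: 3 added slowly, i-Pr2NEt (20 mol %), aminoindanol-derived N-C6F5 triazolium tetrafluoroborate (10 mol %), CH2Cl2, 0 °C to rt; then DBU (1.5 equiv), 0 °C
Reagents that add atoms: none
Why: The amine base generates the nitronate of 2 (the nitro group makes its α-carbon far more acidic than the aldehyde α-carbon), which adds to the β-carbon of 3 (nitro-Michael addition) to give keto aldehyde 4; the triazolylidene then adds to the aldehyde and the Breslow intermediate attacks the methyl ketone (intramolecular crossed aldehyde–ketone benzoin reaction) to give ketol 5, and DBU finally expels nitrite from the β-nitro ketone (E1cB) to give enone 6. The closest known reaction types are the amine/carbene Michael–benzoin cascades and the carbene-catalysed cyclisation of keto aldehydes to six-membered tertiary α-ketols. Ring A closes in the 6-exo-trig mode at the ketone carbonyl. The only stereocentre that survives, the methyl-bearing carbinol carbon, is set by the chiral aminoindanol backbone of the carbene, which shields one face of the enaminol while its hydroxyl proton is passed to the ketone oxygen; the nitro-bearing centre forms without control and is erased by the elimination. The step needs chemoselectivity (one Michael addition, ring closure before loss of nitrous acid, no Stetter addition to 3, no aldol), which should be secured by slow addition of 3, by using only the weak base until the ring is closed, by the low Stetter activity of triazolylidenes toward alkyl vinyl ketones at room temperature, and by the six-membered geometry that holds the ketone next to the acyl anion.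

Step 3
Reactants: 6 (S)-6-hydroxy-6-methylcyclohex-2-en-1-one
Product: 7 (S)-6-methyl-6-(triethylsilyloxy)cyclohex-2-en-1-one
Conditions: Et3SiOTf, 2,6-lutidine, CH2Cl2, −78 °C
Reagents that add atoms: triethylsilyl trifluoromethanesulfonate, CC[Si](CC)(CC)OS(=O)(=O)C(F)(F)F
Why: Silyl ether formation on the tertiary alcohol protects it for the organometallic step and stores the oxygen that later closes the oxirane.

Step 4
Reactants: 8 (S)-cyclohex-3-ene-1-carboxylic acid
Product: 9 (1S,4S,5S)-4-bromo-6-oxabicyclo[3.2.1]octan-7-one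
Conditions: NBS, CH2Cl2, 0 °C to rt
Reagents that add atoms: N-bromosuccinimide, O=C1CCC(=O)N1Br
Why: Bromolactonisation: the carboxylate opens the bromonium ion on its own face, so the lactone oxygen is cis to the carboxyl carbon and the bromine is trans to that oxygen on the next carbon.

Step 5
Reactants: 9 (1S,4S,5S)-4-bromo-6-oxabicyclo[3.2.1]octan-7-one
Product: 11 methyl (1S,3S,6R)-7-oxabicyclo[4.1.0]heptane-3-carboxylate, via sodium alkoxide 10 (not isolated)
Conditions: NaOMe, MeOH, 0 °C
Reagents that add atoms: sodium methoxide, C[O-].[Na+]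
Why: Methanolysis of the lactone frees an alkoxide anti to the bromide, which closes by intramolecular SN2 (Williamson type) to the epoxide cis to the ester.

Step 6
Reactants: 11 methyl (1S,3S,6R)-7-oxabicyclo[4.1.0]heptane-3-carboxylate
Product: 12 methyl (1S,3R,4R)-3-bromo-4-hydroxycyclohexane-1-carboxylate
Conditions: LiBr, AcOH, THF, rt
Reagents that add atoms: lithium bromide, [Li+].[Br-]
Why: Acid-assisted epoxide opening by bromide follows the Fürst–Plattner rule (trans-diaxial opening of the half-chair with the ester equatorial), placing bromine on the carbon nearer the ester and trans to it, and the hydroxyl on the far carbon.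

Step 7
Reactants: 12 methyl (1S,3R,4R)-3-bromo-4-hydroxycyclohexane-1-carboxylate
Product: 13 methyl (1S,3R)-3-bromo-4-oxocyclohexane-1-carboxylate
Conditions: Dess–Martin periodinane, NaHCO3, CH2Cl2, 0 °C
Reagents that add atoms: none
Why: Buffered Dess–Martin oxidation of the secondary alcohol gives the α-bromo ketone while leaving the axial C–Br centre untouched.

Step 8
Reactants: 13 methyl (1S,3R)-3-bromo-4-oxocyclohexane-1-carboxylate
Product: 14 methyl (1S,3R,4S)-3-bromo-4-hydroxy-4-methylcyclohexane-1-carboxylate
Conditions: MeMgBr (1.05 equiv), Et2O/toluene, −78 °C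
Reagents that add atoms: methylmagnesium bromide, C[Mg]Br
Why: Grignard addition is faster at the ketone than at the ester at low temperature and runs along the axial trajectory anti to the axial C–Br bond (polar Felkin–Anh/Cornforth control), so methyl ends trans and hydroxyl cis to bromine (syn-bromohydrin).

Step 9
Reactants: 14 methyl (1S,3R,4S)-3-bromo-4-hydroxy-4-methylcyclohexane-1-carboxylate
Product: 15 methyl (1S,3R,4S)-3-bromo-4-methyl-4-(triethylsilyloxy)cyclohexane-1-carboxylate
Conditions: Et3SiOTf, 2,6-lutidine, CH2Cl2, 0 °C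
Reagents that add atoms: triethylsilyl trifluoromethanesulfonate, CC[Si](CC)(CC)OS(=O)(=O)C(F)(F)F
Why: Silyl ether formation masks the tertiary alcohol so that later bases cannot trigger rearrangement of the cis-bromohydrin.

Step 10
Reactants: 15 methyl (1S,3R,4S)-3-bromo-4-methyl-4-(triethylsilyloxy)cyclohexane-1-carboxylate
Product: 18 1-[(1R,3R,4S)-3-bromo-4-methyl-4-(triethylsilyloxy)cyclohexyl]ethan-1-one, via silyl ketone 16 (not isolated), via epimeric ketone 17 (not isolated)
Conditions: LiCH2SiMe3 (2.2 equiv), THF/pentane, −78 to 0 °C; MeOH; then K2CO3 (cat.), MeOH, 0 °C to rt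
Reagents that add atoms: (trimethylsilyl)methyllithium, [Li]C[Si](C)(C)C
Why: Acyl substitution by the silylmethyl anion stops at the α-silyl enolate, methanolysis removes silicon, and the carbonate equilibrates the ketone α-carbon by enolisation to the isomer whose chair carries bromine, methyl and acetyl all equatorial, which should set the side-chain-bearing ring B carbon cis to bromine (thermodynamic control).

Step 11
Reactants: 18 1-[(1R,3R,4S)-3-bromo-4-methyl-4-(triethylsilyloxy)cyclohexyl]ethan-1-one
Product: 19 1-[(1R,3R,4S)-3-bromo-4-methyl-4-(triethylsilyloxy)cyclohexyl]ethenyl trifluoromethanesulfonate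
Conditions: KN(SiMe3)2, PhNTf2, THF, −78 °C
Reagents that add atoms: N-phenylbis(trifluoromethanesulfonimide), O=S(=O)(N(c1ccccc1)S(=O)(=O)C(F)(F)F)C(F)(F)F
Why: Kinetic deprotonation of the methyl group by the hindered amide and O-triflation of the less substituted enolate give the 1,1-disubstituted alkenyl triflate without enolising toward the ring.

Step 12
Reactants: 19 1-[(1R,3R,4S)-3-bromo-4-methyl-4-(triethylsilyloxy)cyclohexyl]ethenyl trifluoromethanesulfonate
Product: 20 2-[(1R,3R,4S)-3-bromo-4-methyl-4-(triethylsilyloxy)cyclohexyl]prop-2-en-1-ol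
Conditions: Bu3SnCH2OH, Pd(PPh3)4 (5 mol %), LiCl, THF, 65 °C
Reagents that add atoms: (tributylstannyl)methanol, CCCC[Sn](CO)(CCCC)CCCC
Why: Migita–Kosugi–Stille coupling transfers the hydroxymethyl group to the alkenyl triflate and so creates the 1,1-disubstituted alkene of the linker; the secondary alkyl bromide is inert to this catalyst.

Step 13
Reactants: 20 2-[(1R,3R,4S)-3-bromo-4-methyl-4-(triethylsilyloxy)cyclohexyl]prop-2-en-1-ol
Product: 21 {[(1S,2R,4R)-2-bromo-4-(3-iodoprop-1-en-2-yl)-1-methylcyclohexyl]oxy}triethylsilane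
Conditions: I2, PPh3, imidazole, CH2Cl2, 0 °C, dark; used at once
Reagents that add atoms: iodine, II
Why: Garegg–Samuelsson (Appel-type) iodination converts the primary allylic alcohol to the iodide by SN2 at carbon without touching a stereocentre.

Step 14
Reactants: 7 (S)-6-methyl-6-(triethylsilyloxy)cyclohex-2-en-1-one; 21 {[(1S,2R,4R)-2-bromo-4-(3-iodoprop-1-en-2-yl)-1-methylcyclohexyl]oxy}triethylsilane
Product: 23 (2S,5S,6R)-6-{2-[(1R,3R,4S)-3-bromo-4-methyl-4-(triethylsilyloxy)cyclohexyl]prop-2-en-1-yl}-2-methyl-5-(prop-1-en-2-yl)-2-(triethylsilyloxy)cyclohexan-1-one, via magnesium enolate 22 (not isolated)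
Conditions: isopropenylMgBr (1.05 equiv), CuBr·SMe2 (10 mol %), THF, −78 °C; then 21 (1.2 equiv), DMPU, −78 to 0 °C
Reagents that add atoms: isopropenylmagnesium bromide, C=C(C)[Mg]Br
Why: Copper-catalysed conjugate addition followed by enolate alkylation (three-component coupling): isopropenyl should enter axially, anti to the pseudo-axial silyloxy group across the ring; the enolate can form only toward the former α-carbon because the other α-carbon is quaternary; and the allylic iodide is attacked anti to the new isopropenyl group, giving the trans arrangement that is also the thermodynamic one at this epimerisable centre.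

Step 15
Reactants: 23 the ketone of step 14
Product: 24 (1S,2S,5S,6R)-6-{2-[(1R,3R,4S)-3-bromo-4-methyl-4-(triethylsilyloxy)cyclohexyl]prop-2-en-1-yl}-2-methyl-5-(prop-1-en-2-yl)-2-(triethylsilyloxy)cyclohexan-1-ol
Conditions: NaBH4, MeOH/THF, −20 °C
Reagents that add atoms: none

Why: Borohydride reduction: hydride should arrive along the axial trajectory, on the face opposite the axial methyl group of the neighbouring quaternary carbon, giving the equatorial alcohol trans to the silyloxy oxygen.

Step 16
Reactants: 24 the alcohol of step 15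
Product: 25 (1S,2S,5S,6R)-6-{2-[(1R,3R,4S)-3-bromo-4-methyl-4-(triethylsilyloxy)cyclohexyl]prop-2-en-1-yl}-2-methyl-5-(prop-1-en-2-yl)-2-(triethylsilyloxy)cyclohexyl methanesulfonate
Conditions: MsCl, Et3N, CH2Cl2, 0 °C
Reagents that add atoms: methanesulfonyl chloride, CS(=O)(=O)Cl
Why: Sulfonate ester formation at the only free hydroxyl proceeds with retention at carbon and turns it into the leaving group for oxirane closure.

Step 17
Reactants: 25 the mesylate of step 16
Product: 27 (1S,2R,4R)-2-bromo-1-methyl-4-{3-[(1R,2R,3S,6S)-6-methyl-3-(prop-1-en-2-yl)-7-oxabicyclo[4.1.0]heptan-2-yl]prop-1-en-2-yl}cyclohexan-1-ol, via ammonium alkoxide 26 (not isolated)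
Conditions: Bu4NF (3 equiv), THF, 0 °C to rt; neutral aqueous work-up
Reagents that add atoms: none
Why: Fluoride cleaves both silyl ethers and the ring A tertiary alkoxide displaces the vicinal mesylate by intramolecular SN2 (Williamson epoxide closure) with inversion at the CH, so the oxirane oxygen is the one already fixed on the methyl-bearing carbon and lies cis to the side chain; the ring B alkoxide has a cis bromide and cannot close.

**Compound list**

1 | acrolein | C=CC=O | starting material
2 | 3-nitropropanal | O=CCC[N+](=O)[O-] | intermediate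
3 | methyl vinyl ketone | CC(=O)C=C | starting material
4 | 3-nitro-6-oxoheptanal (racemic) | CC(=O)CCC(CC=O)[N+](=O)[O-] | intermediate
5 | (2S)-2-hydroxy-2-methyl-5-nitrocyclohexan-1-one (both epimers at C5) | O=C1CC([N+](=O)[O-])CC[C@]1(C)O | intermediate
6 | (S)-6-hydroxy-6-methylcyclohex-2-en-1-one | O=C1C=CCC[C@]1(C)O | intermediate
7 | (S)-6-methyl-6-(triethylsilyloxy)cyclohex-2-en-1-one | O=C1C=CCC[C@]1(C)O[Si](CC)(CC)CC | intermediate
8 | (S)-cyclohex-3-ene-1-carboxylic acid | O=C(O)[C@H]1CCC=CC1 | starting material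
9 | (1S,4S,5S)-4-bromo-6-oxabicyclo[3.2.1]octan-7-one | O=C2[C@H]1CC[C@H](Br)[C@@H](O2)C1 | intermediate
10 | sodium alkoxide of methyl (1S,3S,4S)-4-bromo-3-hydroxycyclohexane-1-carboxylate | COC(=O)[C@H]1CC[C@H](Br)[C@@H]([O-])C1.[Na+] | intermediate
11 | methyl (1S,3S,6R)-7-oxabicyclo[4.1.0]heptane-3-carboxylate (epoxide cis to ester) | COC(=O)[C@H]1CC[C@H]2O[C@H]2C1 | intermediate
12 | methyl (1S,3R,4R)-3-bromo-4-hydroxycyclohexane-1-carboxylate | COC(=O)[C@H]1CC[C@@H](O)[C@H](Br)C1 | intermediate
13 | methyl (1S,3R)-3-bromo-4-oxocyclohexane-1-carboxylate | COC(=O)[C@H]1CCC(=O)[C@H](Br)C1 | intermediate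
14 | methyl (1S,3R,4S)-3-bromo-4-hydroxy-4-methylcyclohexane-1-carboxylate | COC(=O)[C@H]1CC[C@](C)(O)[C@H](Br)C1 | intermediate
15 | methyl (1S,3R,4S)-3-bromo-4-methyl-4-(triethylsilyloxy)cyclohexane-1-carboxylate | COC(=O)[C@H]1CC[C@](C)(O[Si](CC)(CC)CC)[C@H](Br)C1 | intermediate
16 | 1-[(1S,3R,4S)-3-bromo-4-methyl-4-(triethylsilyloxy)cyclohexyl]-2-(trimethylsilyl)ethan-1-one | C[Si](C)(C)CC(=O)[C@H]1CC[C@](C)(O[Si](CC)(CC)CC)[C@H](Br)C1 | intermediate
17 | 1-[(1S,3R,4S)-3-bromo-4-methyl-4-(triethylsilyloxy)cyclohexyl]ethan-1-one | CC(=O)[C@H]1CC[C@](C)(O[Si](CC)(CC)CC)[C@H](Br)C1 | intermediate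
18 | 1-[(1R,3R,4S)-3-bromo-4-methyl-4-(triethylsilyloxy)cyclohexyl]ethan-1-one (acetyl, Br and O all cis) | CC(=O)[C@@H]1CC[C@](C)(O[Si](CC)(CC)CC)[C@H](Br)C1 | intermediate
19 | 1-[(1R,3R,4S)-3-bromo-4-methyl-4-(triethylsilyloxy)cyclohexyl]ethenyl trifluoromethanesulfonate | C=C(OS(=O)(=O)C(F)(F)F)[C@@H]1CC[C@](C)(O[Si](CC)(CC)CC)[C@H](Br)C1 | intermediate
20 | 2-[(1R,3R,4S)-3-bromo-4-methyl-4-(triethylsilyloxy)cyclohexyl]prop-2-en-1-ol | C=C(CO)[C@@H]1CC[C@](C)(O[Si](CC)(CC)CC)[C@H](Br)C1 | intermediate
21 | {[(1S,2R,4R)-2-bromo-4-(3-iodoprop-1-en-2-yl)-1-methylcyclohexyl]oxy}triethylsilane | C=C(CI)[C@@H]1CC[C@](C)(O[Si](CC)(CC)CC)[C@H](Br)C1 | intermediate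
22 | bromomagnesium enolate of (2S,5S)-2-methyl-5-(prop-1-en-2-yl)-2-(triethylsilyloxy)cyclohexan-1-one | Br[Mg]OC1=C[C@@H](C(C)=C)CC[C@]1(C)O[Si](CC)(CC)CC | intermediate
23 | (2S,5S,6R)-6-{2-[(1R,3R,4S)-3-bromo-4-methyl-4-(triethylsilyloxy)cyclohexyl]prop-2-en-1-yl}-2-methyl-5-(prop-1-en-2-yl)-2-(triethylsilyloxy)cyclohexan-1-one | C=C(C[C@@H]1[C@@H](C(=C)C)CC[C@](C)(O[Si](CC)(CC)CC)C1=O)[C@@H]1CC[C@](C)(O[Si](CC)(CC)CC)[C@H](Br)C1 | intermediate
24 | (1S,2S,5S,6R)-alcohol from 23 (hydroxyl trans to the silyloxy oxygen and to the side chain) | C=C(C[C@@H]1[C@@H](C(=C)C)CC[C@](C)(O[Si](CC)(CC)CC)[C@H]1O)[C@@H]1CC[C@](C)(O[Si](CC)(CC)CC)[C@H](Br)C1 | intermediate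
25 | methanesulfonate of 24 | C=C(C[C@@H]1[C@@H](C(=C)C)CC[C@](C)(O[Si](CC)(CC)CC)[C@H]1OS(C)(=O)=O)[C@@H]1CC[C@](C)(O[Si](CC)(CC)CC)[C@H](Br)C1 | intermediate
26 | tetrabutylammonium alkoxide of the doubly desilylated mesylate | C=C(C[C@@H]1[C@@H](C(=C)C)CC[C@](C)([O-])[C@H]1OS(C)(=O)=O)[C@@H]1CC[C@](C)(O)[C@H](Br)C1.CCCC[N+](CCCC)(CCCC)CCCC | intermediate
27 | (1S,2R,4R)-2-bromo-1-methyl-4-{3-[(1R,2R,3S,6S)-6-methyl-3-(prop-1-en-2-yl)-7-oxabicyclo[4.1.0]heptan-2-yl]prop-1-en-2-yl}cyclohexan-1-ol (CNP0213097.1) | C=C(C[C@@H]1[C@@H](C(=C)C)CC[C@]2(C)O[C@H]12)[C@@H]1CC[C@](C)(O)[C@H](Br)C1 | target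

**Step count and risks**

Total step count: 17. Longest linear sequence: 14 steps (8 to 27, steps 4–17).

Steps most likely to fail:

1. Step 2. The nitro aldehyde may self-condense (nitroaldol) or lose nitrous acid before the ring closes, and enantioface control in the benzoin addition may be incomplete. The fallback starts from 3 and keeps both ring bonds in one operation. Michael–Wittig annulation of 3 with commercial ethyl 3-oxo-4-(triphenylphosphoranylidene)butanoate (NaH cat., THF, reflux) gives ethyl 4-methyl-2-oxocyclohex-3-ene-1-carboxylate F1. Ester hydrolysis and decarboxylation (aq. NaOH, then H3O+, heat) give 3-methylcyclohex-2-en-1-one F2. Asymmetric epoxidation with H2O2 under a 9-amino-9-deoxy-epi-cinchona primary amine salt gives (1S,6S)-6-methyl-7-oxabicyclo[4.1.0]heptan-2-one F3. Wharton transposition (N2H4·H2O, AcOH, MeOH) gives (S)-1-methylcyclohex-2-en-1-ol F4. A Schenck ene reaction with singlet oxygen (O2, light, tetraphenylporphyrin) gives (6S)-6-hydroxy-6-methylcyclohex-2-en-1-yl hydroperoxide F5, which Ac2O/pyridine dehydrates in the same flask to 6, where the route resumes.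

2. Step 14. Facial selectivity in the conjugate addition may be low if conformers with the silyloxy group pseudo-equatorial react, and the magnesium enolate may undergo proton transfer or double alkylation. The fallback starts from 7 and separates the two events under reagent control. Hayashi–Miyaura addition of potassium isopropenyltrifluoroborate ([RhCl(C2H4)2]2, matched BINAP antipode, dioxane/H2O) gives (2S,5S)-2-methyl-5-(prop-1-en-2-yl)-2-(triethylsilyloxy)cyclohexan-1-one F6. Its lithium enolate (LiN(i-Pr)2, THF, −78 °C; only one α-carbon carries hydrogen) is alkylated with 21 (DMPU) to return to 23.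

3. Step 17. A 1,2-shift of a ring bond (semipinacol ring contraction) may outrun oxirane closure, because alkoxide and mesylate are trans-diequatorial in the resting chair. The fallback starts from 24 and ends at 27 through a trans-diaxial closure. Mitsunobu inversion (4-nitrobenzoic acid, PPh3, diisopropyl azodicarboxylate) gives the inverted 4-nitrobenzoate F7. Bu4NF, then K2CO3/MeOH, give the triol with a cis-diol on ring A F8. MeC(OMe)3 with pyridinium p-toluenesulfonate gives the cyclic orthoacetate F9. Acetyl bromide opens the derived acetoxonium ion at the tertiary carbon to the trans-diaxial bromo acetate F10. K2CO3/MeOH then frees the secondary alkoxide, which displaces the axial tertiary bromide to give 27.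

Further compounds
F1 | step 2 | ethyl 4-methyl-2-oxocyclohex-3-ene-1-carboxylate | CCOC(=O)C1CCC(C)=CC1=O
F2 | step 2 | 3-methylcyclohex-2-en-1-one | CC1=CC(=O)CCC1
F3 | step 2 | (1S,6S)-6-methyl-7-oxabicyclo[4.1.0]heptan-2-one | O=C1CCC[C@]2(C)O[C@H]12
F4 | step 2 | (S)-1-methylcyclohex-2-en-1-ol | C1=CCCC[C@]1(C)O
F5 | step 2 | (6S)-6-hydroxy-6-methylcyclohex-2-en-1-yl hydroperoxide | OOC1C=CCC[C@]1(C)O
F6 | step 14 | (2S,5S)-2-methyl-5-(prop-1-en-2-yl)-2-(triethylsilyloxy)cyclohexan-1-one | C1[C@@H](C(=C)C)CC[C@](C)(O[Si](CC)(CC)CC)C1=O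
F7 | step 17 | 4-nitrobenzoate of the C1 epimer of 24 | C=C(C[C@@H]1[C@@H](C(=C)C)CC[C@](C)(O[Si](CC)(CC)CC)[C@@H]1OC(=O)c2ccc(cc2)[N+](=O)[O-])[C@@H]1CC[C@](C)(O[Si](CC)(CC)CC)[C@H](Br)C1
F8 | step 17 | triol with cis-diol on ring A | C=C(C[C@@H]1[C@@H](C(=C)C)CC[C@](C)(O)[C@@H]1O)[C@@H]1CC[C@](C)(O)[C@H](Br)C1
F9 | step 17 | cyclic methyl orthoacetate of F8 | C=C(C[C@@H]1[C@@H](C(=C)C)CC[C@]2(C)OC(C)(OC)O[C@H]12)[C@@H]1CC[C@](C)(O)[C@H](Br)C1
F10 | step 17 | trans-diaxial tertiary bromide / secondary acetate | C=C(C[C@@H]1[C@@H](C(=C)C)CC[C@@](C)(Br)[C@@H]1OC(C)=O)[C@@H]1CC[C@](C)(O)[C@H](Br)C1
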